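Readings and results were computed for an exercise.

Over its first reading, substrate falls faster in the east run, charged at 0.60 M, than in the south flask, charged at 0.40 M: the logarithmic loss per minute is 5.26 min⁻¹ against 4.75 min⁻¹.

| flask | substrate | remark | time |
|---|---|---|---|
| south | 0.40 M | the very flask that is asked about, followed so far |  |
| east | 0.60 M | run made earlier |  |
| flask | 0.40 M |  | 30 min |

| run | time / min | target / % | substrate / % |
|---|---|---|---|
| south | 0.167 | 4.4 | 45.2 |
| south | 0.417 | 8.3 | 19.5 |
| south | 1.00 | 8.9 | 3.8 |
| south | 2.00 | 5.1 | 0.3 |
| south | 5.00 | 0.8 | 0.1 |
| south | 12.0 | 0 | 0.1 |
| east | 0.200 | 4.3 | 34.9 |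
| east | 0.500 | 7.6 | 12.5 |
| east | 1.33 | 7.0 | 1.5 |
| east | 3.00 | 2.6 | 0 |
| east | 8.00 | 0.1 | 0 |
| east | 20.0 | 0.2 | 0 |

(scatter of a reading: 0.3 percentage points)

- percentages count the substrate that a species holds: one self-condensation product counts as two
- the numbers in the tables scatter with a standard deviation of 0.3 percentage points
- candidate steps: substrate <-> intermediate; intermediate <-> target; 2 substrate -> self-condensation product; intermediate -> decomposed reagent

* time up to 30 min at which target stands highest
* the amount of target, in percent of the substrate charged, at that time
* earliest time at which at least nineteen twentieths of that best amount are there, in min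
* latest time at which they still are, in min

A first-order step, substrate to intermediate, gives one constant k whatever the charge, so these two readings call for a second step. Self-condensation adds a term q·a, where a is the fraction of the charge still present as substrate and q scales with the charge. Over the first reading the mean a is 0.690 in the south flask and 0.618 in the east run. For the south flask I therefore read q = 2.14 min⁻¹ and k = 3.28 min⁻¹.

I carry the self-condensation ratio R = q/k = 0.653: the rate of self-condensation over the rate of passing into intermediate at the moment of charging, a selectivity factor proportional to the charge. At a later moment the comparison stands at R·a, so it drifts towards the first-order step. Integrated, my estimate of the share of the charge condensed is 1 − ln(1 + R)/R, which is 23.0% for the south flask.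

In this estimate the remaining steps act on the other 77.0%, and the return from intermediate to substrate stays outside my share. In the south flask target drops from 8.9% to 5.1% as substrate drops from 3.8% to 0.3%. So I put the peak between 0.417 min and 1.00 min, a little above 8.9%.

The forecast, reasoning “so self-condensation competes early”, gives 9.4% at 0.7 min, with the band from 0.47 min to 1 min.

The south flask gives 9.47% at 0.701 min, with the band from 0.505 min to 0.965 min.

    substrate ⇌ intermediate (K = 2.13, k = 0.0531 s⁻¹)
    intermediate ⇌ target (K = 2.42, k = 0.0352 s⁻¹)
    2 substrate → self-condensation product (k = 0.0567 M⁻¹ s⁻¹)
    intermediate → decomposed reagent (k = 0.128 s⁻¹)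

At 0.185 min intermediate in the south flask passes into decomposed reagent 3.6 times as fast as into target (forward rate of that step), and at 30.0 min the flask holds 70.1% decomposed reagent and 29.9% self-condensation product, more than my 23.0%. Charged at 0.10 M, R becomes 0.163, my share 7.37%, and 9.47% scaled by the uncondensed part 11.4%; that neighbour flask ends with 10.4% self-condensation product and reaches a best of 11.9%.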